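The labels, the protecting-group logic and the catalyst requirement are stated before the steps; the route has not been run, so every outcome is an expectation.

**Strategy.** The route rests on cutting the C2′–C3′ bond of the dihydrofuran ring fused to ring B, and likewise C2–C3 of the ring fused to ring A. Each ring then unfolds to an aryl benzyl ether carrying a diaryldiazomethane carbon ortho to the oxygen, so that C3′ (or C3) lies 1,5 to the benzylic C2′–H (or C2–H) bond across O1′ (or O1): this is the feature exploited. In one operation a chiral dirhodium catalyst converts bis(diazo) diether 21, generated from bis(hydrazone) 20, into both rings by carbene C–H insertion, fixing C3 and C3′; acid then relays the cis C2 and C2′ centres to trans. The stilbene is attached last.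

Key step: step 13

Labels: ring A is the benzene ring that carries the styryl group, ring B the benzene ring of the second dihydrobenzofuran, ring C the 2,4-dihydroxyphenyl ring. Unprimed locants (O1, C2, C3, C3a to C7a) belong to the dihydrobenzofuran fused to ring A, primed locants to the one fused to ring B; C2 is bonded to C7′. The target is (2S,3S,2′S,3′S), both rings 2,3-trans. TIPS = triisopropylsilyl, TBS = tert-butyldimethylsilyl.

Protecting groups: silyl ethers are used because the ring fused to ring B is a cyclic 2,4-dioxygenated benzyl aryl ether; a Lewis-acid dealkylation at the end could reopen it and let it re-close through O4′ instead of O1′.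

Catalyst: Rh2(PTAD)4 is taken as whichever antipode gives the (3S,3′S) sense.

**Route**

Step 1
Reactants: 1 1-bromo-3,5-dimethoxybenzene; 2 3,5-dimethoxybenzoyl chloride
Product: 3 (2-bromo-4,6-dimethoxyphenyl)(3,5-dimethoxyphenyl)methanone
Conditions: AlCl3, CH2Cl2, 0 °C → rt
Reagents that add atoms: none
Why: Friedel–Crafts acylation should take place at C2 of 1, which is para to one methoxy group and ortho to the other, rather than at the position flanked by both methoxy groups.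

Step 2
Reactants: 3 (2-bromo-4,6-dimethoxyphenyl)(3,5-dimethoxyphenyl)methanone
Product: 4 (2-bromo-4,6-dihydroxyphenyl)(3,5-dihydroxyphenyl)methanone
Conditions: BBr3 (6 equiv), CH2Cl2, −78 °C → rt; H2O
Reagents that add atoms: none
Why: Lewis-acid cleavage of aryl methyl ethers with BBr3 should remove all four methyl groups at this robust benzophenone stage, where no acid-labile ring exists yet.

Step 3
Reactants: 4 (2-bromo-4,6-dihydroxyphenyl)(3,5-dihydroxyphenyl)methanone
Product: 5 {2-bromo-6-hydroxy-4-[(triisopropylsilyl)oxy]phenyl}{3,5-bis[(triisopropylsilyl)oxy]phenyl}methanone (ketophenol A)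
Conditions: TIPSCl (3.2 equiv), imidazole, DMF, 0 °C → rt
Reagents that add atoms: chlorotriisopropylsilane, CC(C)[Si](Cl)(C(C)C)C(C)C
Why: Silylation of phenols should stop after the three unhindered hydroxyl groups, because the fourth is hydrogen-bonded to the ketone and flanked by it.

Step 4
Reactants: 6 2,4-dimethoxybenzaldehyde; 7 N,3,5-trimethoxy-N-methylbenzamide
Product: 11 3-(3,5-dimethoxybenzoyl)-2,4-dimethoxybenzaldehyde, via lithium α-amino alkoxide 8 (not isolated), via C3-lithiated α-amino alkoxide 9 (not isolated), via tetrahedral dilithium adduct 10 (not isolated)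
Conditions: N-methylpiperazine, n-BuLi, THF, −20 °C; then n-BuLi, TMEDA, −20 → 0 °C; then 7, −78 °C → rt; aq. HCl
Reagents that add atoms: none
Why: Directed ortho-lithiation of an aldehyde masked in situ as its lithium α-amino alkoxide should occur at C3 between the two methoxy groups, and acylation of the aryllithium by the Weinreb amide stops at the ketone because the tetrahedral adduct survives until the acidic work-up, which also frees the aldehyde.

Step 5
Reactants: 11 3-(3,5-dimethoxybenzoyl)-2,4-dimethoxybenzaldehyde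
Product: 12 3-(3,5-dihydroxybenzoyl)-2,4-dihydroxybenzaldehyde
Conditions: BBr3 (6 equiv), CH2Cl2, −78 °C → rt; H2O
Reagents that add atoms: none
Why: BBr3 demethylation of the four aryl methyl ethers, the aldehyde and ketone being regenerated from their boron complexes on aqueous work-up.

Step 6
Reactants: 12 3-(3,5-dihydroxybenzoyl)-2,4-dihydroxybenzaldehyde
Product: 13 3-{3,5-bis[(triisopropylsilyl)oxy]benzoyl}-2-hydroxy-4-[(triisopropylsilyl)oxy]benzaldehyde
Conditions: TIPSCl (3.2 equiv), imidazole, DMF, 0 °C → rt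
Reagents that add atoms: chlorotriisopropylsilane, CC(C)[Si](Cl)(C(C)C)C(C)C
Why: Silylation should spare the 2-hydroxyl group, which is chelated to the aldehyde and flanked by two carbonyl-bearing carbons, so that only O1′ of the later ring B stays free.

Step 7
Reactants: 14 2,4-dihydroxybenzaldehyde
Product: 15 2,4-bis[(triisopropylsilyl)oxy]benzaldehyde
Conditions: TIPSOTf (2.4 equiv), 2,6-lutidine, CH2Cl2, 0 °C → rt
Reagents that add atoms: triisopropylsilyl trifluoromethanesulfonate, CC(C)[Si](OS(=O)(=O)C(F)(F)F)(C(C)C)C(C)C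
Why: The silyl triflate is reactive enough to silylate the chelated ortho-hydroxyl group as well as the para one.

Step 8
Reactants: 15 2,4-bis[(triisopropylsilyl)oxy]benzaldehyde
Product: 16 {2,4-bis[(triisopropylsilyl)oxy]phenyl}methanol
Conditions: NaBH4, THF/MeOH, 0 °C
Reagents that add atoms: none
Why: Borohydride reduction of the aldehyde gives the benzylic alcohol that will become C2′ and ring C.

Step 9
Reactants: 13 3-{3,5-bis[(triisopropylsilyl)oxy]benzoyl}-2-hydroxy-4-[(triisopropylsilyl)oxy]benzaldehyde; 16 {2,4-bis[(triisopropylsilyl)oxy]phenyl}methanol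
Product: 17 2-({2,4-bis[(triisopropylsilyl)oxy]phenyl}methoxy)-3-{3,5-bis[(triisopropylsilyl)oxy]benzoyl}-4-[(triisopropylsilyl)oxy]benzaldehyde
Conditions: PPh3, DIAD, THF, 0 °C → rt
Reagents that add atoms: none
Why: Mitsunobu etherification should work because the phenol of 13 is acidic (ortho to two carbonyl groups) and the primary benzylic alcohol 16 is readily activated as its oxyphosphonium salt, without base that could move silyl groups.

Step 10
Reactants: 17 2-({2,4-bis[(triisopropylsilyl)oxy]phenyl}methoxy)-3-{3,5-bis[(triisopropylsilyl)oxy]benzoyl}-4-[(triisopropylsilyl)oxy]benzaldehyde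
Product: 18 [2-({2,4-bis[(triisopropylsilyl)oxy]phenyl}methoxy)-3-(hydroxymethyl)-6-[(triisopropylsilyl)oxy]phenyl]{3,5-bis[(triisopropylsilyl)oxy]phenyl}methanone
Conditions: NaBH4, THF/MeOH, −20 °C
Reagents that add atoms: none
Why: Chemoselective borohydride reduction: the aldehyde reacts, whereas the diaryl ketone, shielded by two ortho oxygen substituents and twisted out of conjugation, should not.

Step 11
Reactants: 5 ketophenol A; 18 [2-({2,4-bis[(triisopropylsilyl)oxy]phenyl}methoxy)-3-(hydroxymethyl)-6-[(triisopropylsilyl)oxy]phenyl]{3,5-bis[(triisopropylsilyl)oxy]phenyl}methanone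
Product: 19 bis(ketone) diether in which O7a of ring A carries the CH2 group on C7′ of ring B and O7a′ of ring B carries the CH2 group of ring C
Conditions: PPh3, DIAD, toluene, 0 °C → rt
Reagents that add atoms: none
Why: A second Mitsunobu etherification joins the two halves through the O1–C2 bond of the future ring fused to ring A, the ortho-acyl phenol of 5 being the acidic partner.

Step 12
Reactants: 19 bis(ketone) diether
Product: 20 bis(hydrazone) of 19 (C=N geometry not defined)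
Conditions: N2H4 (anhydrous, excess), AcOH (cat.), n-BuOH, 110 °C, sealed tube
Reagents that add atoms: hydrazine, NN
Why: Hydrazone condensation, forced by excess hydrazine and heat because both ketones carry two ortho substituents; triisopropylsilyl aryl ethers are chosen to survive it.

Step 13
Reactants: 20 bis(hydrazone)
Product: 24 all-cis bis(dihydrobenzofuran) bromide (2R,3S,2′R,3′S), via bis(diazo) diether 21 (not isolated), via ring-B-closed monodiazo compound 22 (not isolated), via ring-A-closed monodiazo compound 23 (not isolated)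
Conditions: MnO2 (12 equiv), CH2Cl2, 0 °C, filtration through Celite; then slow addition to Rh2(PTAD)4 (4 mol %, enantiomer chosen for the configuration of 24), CH2Cl2, −20 °C → rt
Reagents that add atoms: none
Why: MnO2 dehydrogenates both hydrazones to diaryldiazomethanes, and Rh2(PTAD)4, dirhodium tetrakis[(1-adamantyl)(N-phthalimido)acetate], then expels N2 from each to give a donor/donor rhodium carbene whose carbon (C3′ on ring B, C3 on ring A) takes the hydride-like hydrogen of the ether methylene five atoms away and bonds to that carbon (C2′, C2), in either order (22 or 23). The closest known reaction type is the enantioselective intramolecular C–H insertion of diaryl rhodium carbenes into benzyl aryl ethers, which leads to cis-2,3-diaryl-2,3-dihydrobenzofurans. Each ring closes in the 1,5-C–H insertion mode, the new C2′–C3′ and C2–C3 bonds completing five-membered rings already held together by O1′ and O1. C3′ and C3 are set by the chiral carboxylate pocket of the catalyst, in the same S sense because both carbenes present the same substituent pattern, while C2′ and C2 follow from the compact insertion transition state, which places the two aryl groups cis; the second insertion is again catalyst-controlled, so material of the wrong sense should end up as a separable diastereomer. The step needs site selectivity for the two ArO–CH2–Ar groups: each is the only C–H site that is both 1,5 to a carbene and activated by oxygen and an electron-rich ring, the O4′ neighbour of C3′ is a silyl ether without such a bond, and bromine instead of the styryl group at C4 keeps alkenes away from the carbenes. Slow addition of 21 to the catalyst should keep carbene–diazo coupling slower than the intramolecular insertions.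

Step 14
Reactants: 24 all-cis bis(dihydrobenzofuran) bromide (2R,3S,2′R,3′S)
Product: 25 trans,trans bis(dihydrobenzofuran) bromide (2S,3S,2′S,3′S)
Conditions: CF3CO2H (5 equiv), CH2Cl2, 0 °C
Reagents that add atoms: none
Why: Acid-catalysed epimerisation of 2-aryl-2,3-dihydrobenzofurans: reversible ionisation of the benzylic C2–O1 and C2′–O1′ bonds (cations stabilised by the ortho and para oxygen atoms of ring B and ring C) and re-closure should give the thermodynamically preferred 2,3-trans rings with C3 and C3′ untouched, while the silyl group on O4′ blocks re-closure through the other ortho oxygen of ring B and no stilbene is yet present to be attacked.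

Step 15
Reactants: 25 trans,trans bis(dihydrobenzofuran) bromide; 26 tert-butyldimethyl(4-vinylphenoxy)silane
Product: 27 nonasilyl ether of the target with the (E)-2-[4-(tert-butyldimethylsilyloxy)phenyl]ethenyl group on C4
Conditions: Pd2(dba)3 (3 mol %), P(t-Bu)3·HBF4 (12 mol %), Cy2NMe, 1,4-dioxane, 80 °C
Reagents that add atoms: none
Why: Mizoroki–Heck reaction, in which the bulky electron-rich phosphine should allow oxidative addition of the hindered, electron-rich C4–Br bond and syn insertion followed by syn β-hydride elimination gives the E-stilbene.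

Step 16
Reactants: 27 nonasilyl ether of the target
Product: 28 target, 4-[(2S,3S)-3-(3,5-dihydroxyphenyl)-7-{(2S,3S)-3-(3,5-dihydroxyphenyl)-6-hydroxy-4-[(E)-2-(4-hydroxyphenyl)ethenyl]-2,3-dihydro-1-benzofuran-2-yl}-4-hydroxy-2,3-dihydro-1-benzofuran-2-yl]benzene-1,3-diol
Conditions: TBAF (12 equiv), AcOH (12 equiv), THF, 0 °C → rt, argon
Reagents that add atoms: none
Why: Fluoride cleavage of all nine aryl silyl ethers, buffered with acetic acid so that the phenols stay protonated and neither acid-induced ionisation nor phenoxide-driven quinone-methide opening of the two dihydrofuran rings can scramble C2, C2′ or the O1′/O4′ regiochemistry.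

**Compound list**

1 | 1-bromo-3,5-dimethoxybenzene | COc1cc(Br)cc(OC)c1 | starting material
2 | 3,5-dimethoxybenzoyl chloride | COc1cc(cc(OC)c1)C(Cl)=O | starting material
3 | (2-bromo-4,6-dimethoxyphenyl)(3,5-dimethoxyphenyl)methanone | O=C(c1cc(OC)cc(OC)c1)c1c(OC)cc(OC)cc1Br | intermediate
4 | (2-bromo-4,6-dihydroxyphenyl)(3,5-dihydroxyphenyl)methanone | O=C(c1cc(O)cc(O)c1)c1c(O)cc(O)cc1Br | intermediate
5 | {2-bromo-6-hydroxy-4-[(triisopropylsilyl)oxy]phenyl}{3,5-bis[(triisopropylsilyl)oxy]phenyl}methanone (ketophenol A) | O=C(c1cc(O[Si](C(C)C)(C(C)C)C(C)C)cc(O[Si](C(C)C)(C(C)C)C(C)C)c1)c1c(O)cc(O[Si](C(C)C)(C(C)C)C(C)C)cc1Br | intermediate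
6 | 2,4-dimethoxybenzaldehyde | COc1ccc(C=O)c(OC)c1 | starting material
7 | N,3,5-trimethoxy-N-methylbenzamide (taken as a catalogue compound) | CON(C)C(=O)c1cc(OC)cc(OC)c1 | starting material
8 | lithium (2,4-dimethoxyphenyl)(4-methylpiperazin-1-yl)methanolate (formed in the flask, not isolated) | [Li+].[O-]C(N1CCN(C)CC1)c1ccc(OC)cc1OC | intermediate
9 | lithium (3-lithio-2,4-dimethoxyphenyl)(4-methylpiperazin-1-yl)methanolate (formed in the flask, not isolated) | [Li+].[O-]C(N1CCN(C)CC1)c1ccc(OC)c([Li])c1OC | intermediate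
10 | dilithium tetrahedral adduct of 9 and 7 (formed in the flask, not isolated) | [Li+].[Li+].[O-]C(N1CCN(C)CC1)c1ccc(OC)c(c1OC)C([O-])(N(C)OC)c1cc(OC)cc(OC)c1 | intermediate
11 | 3-(3,5-dimethoxybenzoyl)-2,4-dimethoxybenzaldehyde | COc1ccc(C=O)c(OC)c1C(=O)c1cc(OC)cc(OC)c1 | intermediate
12 | 3-(3,5-dihydroxybenzoyl)-2,4-dihydroxybenzaldehyde | O=Cc1ccc(O)c(C(=O)c2cc(O)cc(O)c2)c1O | intermediate
13 | 3-{3,5-bis[(triisopropylsilyl)oxy]benzoyl}-2-hydroxy-4-[(triisopropylsilyl)oxy]benzaldehyde | O=Cc1ccc(O[Si](C(C)C)(C(C)C)C(C)C)c(C(=O)c2cc(O[Si](C(C)C)(C(C)C)C(C)C)cc(O[Si](C(C)C)(C(C)C)C(C)C)c2)c1O | intermediate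
14 | 2,4-dihydroxybenzaldehyde | O=Cc1ccc(O)cc1O | starting material
15 | 2,4-bis[(triisopropylsilyl)oxy]benzaldehyde | O=Cc1ccc(O[Si](C(C)C)(C(C)C)C(C)C)cc1O[Si](C(C)C)(C(C)C)C(C)C | intermediate
16 | {2,4-bis[(triisopropylsilyl)oxy]phenyl}methanol | OCc1ccc(O[Si](C(C)C)(C(C)C)C(C)C)cc1O[Si](C(C)C)(C(C)C)C(C)C | intermediate
17 | 2-({2,4-bis[(triisopropylsilyl)oxy]phenyl}methoxy)-3-{3,5-bis[(triisopropylsilyl)oxy]benzoyl}-4-[(triisopropylsilyl)oxy]benzaldehyde | O=Cc1ccc(O[Si](C(C)C)(C(C)C)C(C)C)c(C(=O)c2cc(O[Si](C(C)C)(C(C)C)C(C)C)cc(O[Si](C(C)C)(C(C)C)C(C)C)c2)c1OCc1ccc(O[Si](C(C)C)(C(C)C)C(C)C)cc1O[Si](C(C)C)(C(C)C)C(C)C | intermediate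
18 | [2-({2,4-bis[(triisopropylsilyl)oxy]phenyl}methoxy)-3-(hydroxymethyl)-6-[(triisopropylsilyl)oxy]phenyl]{3,5-bis[(triisopropylsilyl)oxy]phenyl}methanone | OCc1ccc(O[Si](C(C)C)(C(C)C)C(C)C)c(C(=O)c2cc(O[Si](C(C)C)(C(C)C)C(C)C)cc(O[Si](C(C)C)(C(C)C)C(C)C)c2)c1OCc1ccc(O[Si](C(C)C)(C(C)C)C(C)C)cc1O[Si](C(C)C)(C(C)C)C(C)C | intermediate
19 | bis(ketone) diether: ring A (4-bromo, 6-TIPSO, 3a-aroyl) linked through O–CH2 to C7′ of ring B (4′-TIPSO, 3a′-aroyl), whose O7a′ carries the 2,4-bis(TIPSO)benzyl group; both aroyl groups are 3,5-bis(TIPSO)benzoyl | O=C(c1cc(O[Si](C(C)C)(C(C)C)C(C)C)cc(O[Si](C(C)C)(C(C)C)C(C)C)c1)c1c(Br)cc(O[Si](C(C)C)(C(C)C)C(C)C)cc1OCc1ccc(O[Si](C(C)C)(C(C)C)C(C)C)c(C(=O)c2cc(O[Si](C(C)C)(C(C)C)C(C)C)cc(O[Si](C(C)C)(C(C)C)C(C)C)c2)c1OCc1ccc(O[Si](C(C)C)(C(C)C)C(C)C)cc1O[Si](C(C)C)(C(C)C)C(C)C | intermediate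
20 | bis(hydrazone) of 19 (C=N geometry not defined) | NN=C(c1cc(O[Si](C(C)C)(C(C)C)C(C)C)cc(O[Si](C(C)C)(C(C)C)C(C)C)c1)c1c(Br)cc(O[Si](C(C)C)(C(C)C)C(C)C)cc1OCc1ccc(O[Si](C(C)C)(C(C)C)C(C)C)c(C(=NN)c2cc(O[Si](C(C)C)(C(C)C)C(C)C)cc(O[Si](C(C)C)(C(C)C)C(C)C)c2)c1OCc1ccc(O[Si](C(C)C)(C(C)C)C(C)C)cc1O[Si](C(C)C)(C(C)C)C(C)C | intermediate
21 | bis(diazo) diether (formed in the flask, not isolated) | [N-]=[N+]=C(c1cc(O[Si](C(C)C)(C(C)C)C(C)C)cc(O[Si](C(C)C)(C(C)C)C(C)C)c1)c1c(Br)cc(O[Si](C(C)C)(C(C)C)C(C)C)cc1OCc1ccc(O[Si](C(C)C)(C(C)C)C(C)C)c(C(=[N+]=[N-])c2cc(O[Si](C(C)C)(C(C)C)C(C)C)cc(O[Si](C(C)C)(C(C)C)C(C)C)c2)c1OCc1ccc(O[Si](C(C)C)(C(C)C)C(C)C)cc1O[Si](C(C)C)(C(C)C)C(C)C | intermediate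
22 | ring-B-closed monodiazo compound, (2′R,3′S)-cis ring on ring B, diazo group still on ring A (formed in the flask, not isolated) | [N-]=[N+]=C(c1cc(O[Si](C(C)C)(C(C)C)C(C)C)cc(O[Si](C(C)C)(C(C)C)C(C)C)c1)c1c(Br)cc(O[Si](C(C)C)(C(C)C)C(C)C)cc1OCc1ccc(O[Si](C(C)C)(C(C)C)C(C)C)c2c1O[C@@H](c1ccc(O[Si](C(C)C)(C(C)C)C(C)C)cc1O[Si](C(C)C)(C(C)C)C(C)C)[C@H]2c1cc(O[Si](C(C)C)(C(C)C)C(C)C)cc(O[Si](C(C)C)(C(C)C)C(C)C)c1 | intermediate
23 | ring-A-closed monodiazo compound, (2R,3S)-cis ring on ring A, diazo group still on ring B (formed in the flask, not isolated) | Brc1cc(O[Si](C(C)C)(C(C)C)C(C)C)cc2c1[C@H](c1cc(O[Si](C(C)C)(C(C)C)C(C)C)cc(O[Si](C(C)C)(C(C)C)C(C)C)c1)[C@H](c1ccc(O[Si](C(C)C)(C(C)C)C(C)C)c(C(=[N+]=[N-])c3cc(O[Si](C(C)C)(C(C)C)C(C)C)cc(O[Si](C(C)C)(C(C)C)C(C)C)c3)c1OCc1ccc(O[Si](C(C)C)(C(C)C)C(C)C)cc1O[Si](C(C)C)(C(C)C)C(C)C)O2 | intermediate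
24 | (2R,3S)-4-bromo-3-[3,5-bis(TIPSO)phenyl]-6-(TIPSO)-2-{(2R,3S)-2-[2,4-bis(TIPSO)phenyl]-3-[3,5-bis(TIPSO)phenyl]-4-(TIPSO)-2,3-dihydro-1-benzofuran-7-yl}-2,3-dihydro-1-benzofuran (both rings 2,3-cis) | Brc1cc(O[Si](C(C)C)(C(C)C)C(C)C)cc2c1[C@H](c1cc(O[Si](C(C)C)(C(C)C)C(C)C)cc(O[Si](C(C)C)(C(C)C)C(C)C)c1)[C@H](c1ccc(O[Si](C(C)C)(C(C)C)C(C)C)c3c1O[C@@H](c1ccc(O[Si](C(C)C)(C(C)C)C(C)C)cc1O[Si](C(C)C)(C(C)C)C(C)C)[C@H]3c1cc(O[Si](C(C)C)(C(C)C)C(C)C)cc(O[Si](C(C)C)(C(C)C)C(C)C)c1)O2 | intermediate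
25 | (2S,3S)-4-bromo-3-[3,5-bis(TIPSO)phenyl]-6-(TIPSO)-2-{(2S,3S)-2-[2,4-bis(TIPSO)phenyl]-3-[3,5-bis(TIPSO)phenyl]-4-(TIPSO)-2,3-dihydro-1-benzofuran-7-yl}-2,3-dihydro-1-benzofuran (both rings 2,3-trans) | Brc1cc(O[Si](C(C)C)(C(C)C)C(C)C)cc2c1[C@H](c1cc(O[Si](C(C)C)(C(C)C)C(C)C)cc(O[Si](C(C)C)(C(C)C)C(C)C)c1)[C@@H](c1ccc(O[Si](C(C)C)(C(C)C)C(C)C)c3c1O[C@H](c1ccc(O[Si](C(C)C)(C(C)C)C(C)C)cc1O[Si](C(C)C)(C(C)C)C(C)C)[C@H]3c1cc(O[Si](C(C)C)(C(C)C)C(C)C)cc(O[Si](C(C)C)(C(C)C)C(C)C)c1)O2 | intermediate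
26 | tert-butyldimethyl(4-vinylphenoxy)silane (taken as a catalogue compound) | C=Cc1ccc(O[Si](C)(C)C(C)(C)C)cc1 | starting material
27 | nonasilyl ether of the target: compound 25 with the (E)-2-[4-(tert-butyldimethylsilyloxy)phenyl]ethenyl group in place of bromine, (2S,3S,2′S,3′S) | CC(C)(C)[Si](C)(C)Oc1ccc(/C=C/c2cc(O[Si](C(C)C)(C(C)C)C(C)C)cc3c2[C@H](c2cc(O[Si](C(C)C)(C(C)C)C(C)C)cc(O[Si](C(C)C)(C(C)C)C(C)C)c2)[C@@H](c2ccc(O[Si](C(C)C)(C(C)C)C(C)C)c4c2O[C@H](c2ccc(O[Si](C(C)C)(C(C)C)C(C)C)cc2O[Si](C(C)C)(C(C)C)C(C)C)[C@H]4c2cc(O[Si](C(C)C)(C(C)C)C(C)C)cc(O[Si](C(C)C)(C(C)C)C(C)C)c2)O3)cc1 | intermediate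
28 | 4-[(2S,3S)-3-(3,5-dihydroxyphenyl)-7-{(2S,3S)-3-(3,5-dihydroxyphenyl)-6-hydroxy-4-[(E)-2-(4-hydroxyphenyl)ethenyl]-2,3-dihydro-1-benzofuran-2-yl}-4-hydroxy-2,3-dihydro-1-benzofuran-2-yl]benzene-1,3-diol | Oc1ccc(/C=C/c2cc(O)cc3c2[C@H](c2cc(O)cc(O)c2)[C@@H](c2ccc(O)c4c2O[C@H](c2ccc(O)cc2O)[C@H]4c2cc(O)cc(O)c2)O3)cc1 | target

**Step count and risks**

Total step count: 16 (ketophenol A: steps 1–3; ring B piece: steps 4–6; ring C piece: steps 7–8; assembly and end game: steps 9–16).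
Longest linear sequence: 11 steps (steps 4, 5, 6, 9, 10, 11, 12, 13, 14, 15, 16).

Steps most likely to fail:

1. Step 13 (double carbene insertion). What may go wrong: carbene formation at the two doubly ortho-substituted diazo carbons may be slow, a carbene may be intercepted by a diazo group of another molecule (azine or alkene formation), or the second insertion may proceed with weaker stereocontrol in the crowded half-cyclised species. Fallback, setting out from 18 and returning at 24: the two rings are closed one after the other by the same known single insertion. Alcohol 18 is condensed with hydrazine (n-BuOH, 110 °C) to the monohydrazone alcohol F1. MnO2 in CH2Cl2 oxidises both the hydrazone and the benzylic alcohol to the diazo aldehyde F2, which is not isolated but added to Rh2(PTAD)4 of the appropriate hand at −20 °C to give the (2R,3S)-cis-dihydrobenzofuran-7-carbaldehyde F3. NaBH4 gives the 7-hydroxymethyl compound F4, and Mitsunobu etherification with ketophenol 5 gives the ketone ether F5. Hydrazine converts this into the hydrazone F6, MnO2 gives the monodiazo compound 22, and the same enantiomer of Rh2(PTAD)4 closes the second ring to 24.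

2. Step 12 (bis-hydrazone formation). What may go wrong: condensation at two diaryl ketones that each carry two ortho substituents may stall, prolonged heating with hydrazine may strip silyl groups, and the ring A hydrazone may displace the neighbouring bromide to form an indazole. Fallback, setting out from 19 and returning at 20: Lawesson's reagent (toluene, 100 °C) converts both carbonyl groups into thiocarbonyl groups to give the bis(thioketone) F7, and the far more electrophilic thiocarbonyl groups then react with hydrazine hydrate in THF at rt to give 20.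

3. Step 4 (one-pot lithiation and acylation). What may go wrong: lithiation may be incomplete or occur next to the amino alkoxide instead of between the methoxy groups, the crowded aryllithium may add slowly to the amide, and residual butyllithium may consume the amide. Fallback, setting out from 7 and returning at 11: purchased 1,3-dimethoxybenzene F8 is lithiated at C2 (n-BuLi, THF, 0 °C → rt) to 2,6-dimethoxyphenyllithium F9, which adds to 7 to give (2,6-dimethoxyphenyl)(3,5-dimethoxyphenyl)methanone F10. Rieche formylation (Cl2CHOMe, TiCl4, CH2Cl2, 0 °C) then enters the 2,6-dimethoxyphenyl ring ortho to one methoxy group and para to the other, meta to the twisted carbonyl, and gives 11.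

Further compounds
F1 | step 13 | monohydrazone of alcohol 18 | OCc1ccc(O[Si](C(C)C)(C(C)C)C(C)C)c(C(=NN)c2cc(O[Si](C(C)C)(C(C)C)C(C)C)cc(O[Si](C(C)C)(C(C)C)C(C)C)c2)c1OCc1ccc(O[Si](C(C)C)(C(C)C)C(C)C)cc1O[Si](C(C)C)(C(C)C)C(C)C
F2 | step 13 | diazo aldehyde (not isolated) | O=Cc1ccc(O[Si](C(C)C)(C(C)C)C(C)C)c(C(=[N+]=[N-])c2cc(O[Si](C(C)C)(C(C)C)C(C)C)cc(O[Si](C(C)C)(C(C)C)C(C)C)c2)c1OCc1ccc(O[Si](C(C)C)(C(C)C)C(C)C)cc1O[Si](C(C)C)(C(C)C)C(C)C
F3 | step 13 | (2R,3S)-2-[2,4-bis(TIPSO)phenyl]-3-[3,5-bis(TIPSO)phenyl]-4-(TIPSO)-2,3-dihydro-1-benzofuran-7-carbaldehyde | O=Cc1ccc(O[Si](C(C)C)(C(C)C)C(C)C)c2c1O[C@@H](c1ccc(O[Si](C(C)C)(C(C)C)C(C)C)cc1O[Si](C(C)C)(C(C)C)C(C)C)[C@H]2c1cc(O[Si](C(C)C)(C(C)C)C(C)C)cc(O[Si](C(C)C)(C(C)C)C(C)C)c1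
F4 | step 13 | [(2R,3S)-2-[2,4-bis(TIPSO)phenyl]-3-[3,5-bis(TIPSO)phenyl]-4-(TIPSO)-2,3-dihydro-1-benzofuran-7-yl]methanol | OCc1ccc(O[Si](C(C)C)(C(C)C)C(C)C)c2c1O[C@@H](c1ccc(O[Si](C(C)C)(C(C)C)C(C)C)cc1O[Si](C(C)C)(C(C)C)C(C)C)[C@H]2c1cc(O[Si](C(C)C)(C(C)C)C(C)C)cc(O[Si](C(C)C)(C(C)C)C(C)C)c1
F5 | step 13 | ketone ether from 5 and F4 (ring B closed, ring A ketone) | O=C(c1cc(O[Si](C(C)C)(C(C)C)C(C)C)cc(O[Si](C(C)C)(C(C)C)C(C)C)c1)c1c(Br)cc(O[Si](C(C)C)(C(C)C)C(C)C)cc1OCc1ccc(O[Si](C(C)C)(C(C)C)C(C)C)c2c1O[C@@H](c1ccc(O[Si](C(C)C)(C(C)C)C(C)C)cc1O[Si](C(C)C)(C(C)C)C(C)C)[C@H]2c1cc(O[Si](C(C)C)(C(C)C)C(C)C)cc(O[Si](C(C)C)(C(C)C)C(C)C)c1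
F6 | step 13 | hydrazone of F5 | NN=C(c1cc(O[Si](C(C)C)(C(C)C)C(C)C)cc(O[Si](C(C)C)(C(C)C)C(C)C)c1)c1c(Br)cc(O[Si](C(C)C)(C(C)C)C(C)C)cc1OCc1ccc(O[Si](C(C)C)(C(C)C)C(C)C)c2c1O[C@@H](c1ccc(O[Si](C(C)C)(C(C)C)C(C)C)cc1O[Si](C(C)C)(C(C)C)C(C)C)[C@H]2c1cc(O[Si](C(C)C)(C(C)C)C(C)C)cc(O[Si](C(C)C)(C(C)C)C(C)C)c1
F7 | step 12 | bis(thioketone) of 19 | S=C(c1cc(O[Si](C(C)C)(C(C)C)C(C)C)cc(O[Si](C(C)C)(C(C)C)C(C)C)c1)c1c(Br)cc(O[Si](C(C)C)(C(C)C)C(C)C)cc1OCc1ccc(O[Si](C(C)C)(C(C)C)C(C)C)c(C(=S)c2cc(O[Si](C(C)C)(C(C)C)C(C)C)cc(O[Si](C(C)C)(C(C)C)C(C)C)c2)c1OCc1ccc(O[Si](C(C)C)(C(C)C)C(C)C)cc1O[Si](C(C)C)(C(C)C)C(C)C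
F8 | step 4 | 1,3-dimethoxybenzene (purchased) | COc1cccc(OC)c1
F9 | step 4 | 2,6-dimethoxyphenyllithium (not isolated) | COc1cccc(OC)c1[Li]
F10 | step 4 | (2,6-dimethoxyphenyl)(3,5-dimethoxyphenyl)methanone | COc1cccc(OC)c1C(=O)c1cc(OC)cc(OC)c1
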